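**Retrosynthetic overview**
- Target ⇒ C4' ketone (syn-selective 1,3-reduction, last step) ⇒ C2'–C3' Mukaiyama aldol between a lactone acetaldehyde (C2–C6, C1', C2') and a C13 enol silane (C3'–C15'). C6 controls C2' (1,3-anti); C2' and C6' together control C4'.
- Lactone aldehyde ⇒ (R)-6-allyl-5,6-dihydropyran-2-one (ozonolysis) ⇒ (S)-6-allyl-δ-valerolactone (selenoxide elimination) ⇒ rac-2-allylcyclopentanone by the key step, a stereoconvergent Baeyer–Villiger ring expansion (1,2-shift of C2 from carbon to oxygen) that sets C6 ⇒ cyclopentanone + allyl bromide.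
- Enol silane ⇒ (S)-4-hydroxytridecan-2-one ⇒ decanal + 2-methoxypropene (catalytic asymmetric acetone aldol, sets C6'); decanal ⇒ 1-bromoheptane + acrolein.
- Ring order: the only ring is bought as a cyclopentanone and expanded to the six-membered lactone before the two fragments are joined; no other ring is formed.

Assumption: the ligand antipode in step 2 and the monooxygenase variant in step 5 are the ones that give the (S) products named; each sense is checked once (Mosher ester of 8; optical rotation of 14 against material from the fallback).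

Locants C2–C6 refer to the lactone ring of the target and C1'–C15' to its side chain.

**Step 1**
Reactants: 1 1-bromoheptane; 2 acrolein
Product: 5 decanal, via heptylmagnesium bromide 3 (not isolated), via silyl enol ether of decanal 4 (not isolated)
Conditions: Mg, THF, rt; then CuBr·SMe2 (5 mol %), Me3SiCl, HMPA, 2, THF, −78 °C; 1 M HCl, rt
Reagents that add atoms: none
Why: Copper-catalysed, Me3SiCl-accelerated conjugate addition of the Grignard reagent to acrolein (Kuwajima–Nakamura conditions) gives the enol silane, which is hydrolysed to the aldehyde; no stereocentre is formed.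

**Step 2**
Reactants: 5 decanal; 6 2-methoxypropene
Product: 8 (S)-4-hydroxytridecan-2-one, via enol ether adduct 7 (not isolated)
Conditions: Ti(OiPr)4 (5 mol %), 2-[(3-bromo-5-tert-butyl-2-hydroxybenzylidene)amino]-2'-hydroxy-1,1'-binaphthyl (single antipode), 3,5-di-tert-butylsalicylic acid, 2,6-di-tert-butyl-4-methylpyridine, 6 as solvent, 0 °C; then 2 M HCl, Et2O, rt
Reagents that add atoms: water, O
Why: Carreira's titanium-catalysed ene-type acetone aldol addition, in which the chiral Ti complex shields one aldehyde face and sets the carbinol centre (the later C6') as S; acid hydrolysis of the enol ether then gives the methyl ketone.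

**Step 3**
Reactants: 8 (S)-4-hydroxytridecan-2-one
Product: 9 (S)-2,4-bis(trimethylsilyloxy)tridec-1-ene
Conditions: Me3SiCl (3 equiv), LiN(iPr)2 (2.3 equiv), THF, −78 °C (internal quench); Et3N, pentane, filter
Reagents that add atoms: chlorotrimethylsilane, C[Si](C)(C)Cl
Why: Kinetic silyl enol ether formation under Corey internal-quench conditions traps the methyl-side enolate before retro-aldol can occur and silylates the alkoxide in the same flask; the stereocentre is not touched.

**Step 4**
Reactants: 10 cyclopentanone; 11 allyl bromide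
Product: 13 rac-2-allylcyclopentanone, via lithium enolate of cyclopentanone 12 (not isolated)
Conditions: LiN(iPr)2 (1.05 equiv), THF, −78 °C; 11, DMPU, −78 → 0 °C
Reagents that add atoms: none
Why: Kinetic lithium enolate alkylation (SN2 on an allylic bromide); a racemate is sufficient because the next step is stereoconvergent.

**Step 5**
Reactants: 13 rac-2-allylcyclopentanone
Product: 14 (S)-6-allyltetrahydro-2H-pyran-2-one
Conditions: (S)-ketone-selective Baeyer–Villiger monooxygenase (TmCHMO-type variant, cell-free extract), NADP+ (cat.), glucose dehydrogenase, D-glucose, air, glycine–NaOH buffer pH 9.5, weakly basic anion-exchange resin (Lewatit MP 62), 5 % MeOH, 30 °C, 24–48 h; then pH 3, EtOAc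
Reagents that add atoms: dioxygen, O=O
Why: Proposed new method: a dynamic kinetic Baeyer–Villiger ring expansion in which the α-proton of 13 exchanges through the enolate at pH 9.5 on the basic resin (estimated half-life of a few hours, faster than oxidation of the mismatched enantiomer) while the enzyme-bound flavin C4a-peroxide adds only to the carbonyl of (S)-13 and the more substituted C2 migrates antiperiplanar to the breaking O–O bond with retention (1,2-shift from carbon to oxygen, five- to six-membered ring), the nucleophilic peroxyflavin leaving the alkene untouched; the closest known reactions are the CHMO-catalysed dynamic kinetic resolution of 2-(benzyloxymethyl)cyclopentanone and the classical kinetic resolution of 2-alkylcyclopentanones, and what is new is the dynamic mode on a plain 2-allyl ketone with the (S) sense, which calls for an engineered variant.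

**Step 6**
Reactants: 14 (S)-6-allyltetrahydro-2H-pyran-2-one
Product: 18 (R)-6-allyl-5,6-dihydro-2H-pyran-2-one, via lactone lithium enolate 15 (not isolated), via 3-phenylselanyl lactone 16 (not isolated), via selenoxide 17 (not isolated)
Conditions: LiN(iPr)2 (1.1 equiv), THF, −78 °C; PhSeBr, −78 °C; then 30 % H2O2, pyridine, CH2Cl2, 0 °C → rt
Reagents that add atoms: none
Why: α-Selenenylation of the lactone enolate followed by selenoxide syn-elimination gives the endocyclic enoate; C6 is not touched and its descriptor changes from S to R only because the CIP priorities change.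

**Step 7**
Reactants: 18 (R)-6-allyl-5,6-dihydro-2H-pyran-2-one
Product: 20 2-[(2S)-6-oxo-3,6-dihydro-2H-pyran-2-yl]acetaldehyde, via secondary ozonide 19 (not isolated)
Conditions: O3, CH2Cl2, −78 °C (Sudan Red 7B end point); PPh3, −78 °C → rt; used crude
Reagents that add atoms: ozone, [O-][O+]=O
Why: Ozonolysis with reductive work-up, in which ozone cleaves the electron-rich terminal alkene much faster than the electron-poor conjugated lactone alkene, and the neutral PPh3 work-up protects the β-acyloxy aldehyde from elimination.

**Step 8**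
Reactants: 20 2-[(2S)-6-oxo-3,6-dihydro-2H-pyran-2-yl]acetaldehyde; 9 (S)-2,4-bis(trimethylsilyloxy)tridec-1-ene
Product: 22 (S)-6-[(2R,6S)-2,6-dihydroxy-4-oxopentadecyl]-5,6-dihydro-2H-pyran-2-one, via 6'-O-trimethylsilyl aldol 21 (not isolated)
Conditions: BF3·OEt2 (1.2 equiv), CH2Cl2, −78 °C; pH 7 buffer; then 1 M HCl, THF, 0 °C
Reagents that add atoms: none
Why: Mukaiyama aldol through an open transition state, in which the polar β-acyloxy substituent (the ring oxygen at C6) directs attack to give the 1,3-anti product (Evans model) and so sets C2'; the remote silyl ether exerts no 1,5-bias, and dilute acid then removes the trimethylsilyl group.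

**Step 9**
Reactants: 22 (S)-6-[(2R,6S)-2,6-dihydroxy-4-oxopentadecyl]-5,6-dihydro-2H-pyran-2-one
Product: 24 (S)-6-[(2S,4S,6S)-2,4,6-trihydroxypentadecyl]-5,6-dihydro-2H-pyran-2-one, via bis(diethylboryl) chelate 23 (not isolated)
Conditions: Et2BOMe (2.2 equiv), THF/MeOH 4:1, −78 °C; NaBH4, −78 °C, 3 h; AcOH, then MeOH co-evaporation
Reagents that add atoms: none
Why: Narasaka–Prasad reduction, in which the boron chelate of either β-hydroxyl (they are 1,5-syn to each other) directs external hydride to the same carbonyl face and gives the all-syn triol with C4' as S; at −78 °C the enoate is not reduced.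

**Compound list**
1 | 1-bromoheptane | CCCCCCCBr | starting material
2 | acrolein | C=CC=O | starting material
3 | heptylmagnesium bromide | CCCCCCC[Mg]Br | intermediate
4 | trimethyl(dec-1-en-1-yloxy)silane (E/Z mixture) | CCCCCCCCC=CO[Si](C)(C)C | intermediate
5 | decanal | CCCCCCCCCC=O | intermediate
6 | 2-methoxypropene | COC(C)=C | starting material
7 | (S)-2-methoxytridec-1-en-4-ol | CCCCCCCCC[C@H](O)CC(=C)OC | intermediate
8 | (S)-4-hydroxytridecan-2-one | CCCCCCCCC[C@H](O)CC(C)=O | intermediate
9 | (S)-2,4-bis(trimethylsilyloxy)tridec-1-ene | CCCCCCCCC[C@H](O[Si](C)(C)C)CC(=C)O[Si](C)(C)C | intermediate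
10 | cyclopentanone | O=C1CCCC1 | starting material
11 | allyl bromide | C=CCBr | starting material
12 | lithium cyclopent-1-en-1-olate | [Li]OC1=CCCC1 | intermediate
13 | rac-2-allylcyclopentanone | C=CCC1CCCC1=O | intermediate
14 | (S)-6-allyltetrahydro-2H-pyran-2-one | C=CC[C@@H]1CCCC(=O)O1 | intermediate
15 | lithium (S)-6-allyl-5,6-dihydro-4H-pyran-2-olate | C=CC[C@@H]1CCC=C(O[Li])O1 | intermediate
16 | (6S)-6-allyl-3-(phenylselanyl)tetrahydro-2H-pyran-2-one (C3 epimers) | C=CC[C@@H]1CCC([Se]c2ccccc2)C(=O)O1 | intermediate
17 | (6S)-6-allyl-3-(phenylseleninyl)tetrahydro-2H-pyran-2-one (mixture at C3 and Se) | C=CC[C@@H]1CCC([Se](=O)c2ccccc2)C(=O)O1 | intermediate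
18 | (R)-6-allyl-5,6-dihydro-2H-pyran-2-one | C=CC[C@@H]1CC=CC(=O)O1 | intermediate
19 | (S)-6-(1,2,4-trioxolan-3-ylmethyl)-5,6-dihydro-2H-pyran-2-one (mixture at the trioxolane carbon) | C1(C[C@@H]2CC=CC(=O)O2)OCOO1 | intermediate
20 | 2-[(2S)-6-oxo-3,6-dihydro-2H-pyran-2-yl]acetaldehyde | O=CC[C@@H]1CC=CC(=O)O1 | intermediate
21 | (S)-6-[(2R,6S)-2-hydroxy-4-oxo-6-(trimethylsilyloxy)pentadecyl]-5,6-dihydro-2H-pyran-2-one | CCCCCCCCC[C@H](O[Si](C)(C)C)CC(=O)C[C@H](O)C[C@@H]1CC=CC(=O)O1 | intermediate
22 | (S)-6-[(2R,6S)-2,6-dihydroxy-4-oxopentadecyl]-5,6-dihydro-2H-pyran-2-one | CCCCCCCCC[C@H](O)CC(=O)C[C@H](O)C[C@@H]1CC=CC(=O)O1 | intermediate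
23 | (S)-6-[(2R,6S)-2,6-bis(diethylboranyloxy)-4-oxopentadecyl]-5,6-dihydro-2H-pyran-2-one | CCCCCCCCC[C@H](OB(CC)CC)CC(=O)C[C@H](OB(CC)CC)C[C@@H]1CC=CC(=O)O1 | intermediate
24 | (S)-6-[(2S,4S,6S)-2,4,6-trihydroxypentadecyl]-5,6-dihydro-2H-pyran-2-one | CCCCCCCCC[C@H](O)C[C@H](O)C[C@H](O)C[C@@H]1CC=CC(=O)O1 | target

**Step count and risks**
Total steps: 9. Longest linear sequence: 6 (steps 4 to 9, from cyclopentanone).

The three steps most likely to fail:

First, the new ring expansion of step 5. The enzyme may show low selectivity for a short 2-allyl chain, the wrong sense, or racemisation that is too slow. The fallback uses only known chemistry, sets out from 10 and comes back at 14. Cyclopentanone 10 is condensed with SAMP to the hydrazone (S)-N-cyclopentylidene-2-(methoxymethyl)pyrrolidin-1-amine F1. Deprotonation with LiN(iPr)2 and alkylation with allyl bromide 11 at −100 °C (Enders alkylation, auxiliary control) gives (S)-N-[(S)-2-allylcyclopentylidene]-2-(methoxymethyl)pyrrolidin-1-amine F2. Two-phase cleavage with aqueous oxalic acid/Et2O spares the alkene, returns the auxiliary and gives (S)-2-allylcyclopentanone F3. A conventional stereoretentive Baeyer–Villiger oxidation (Me3SiOOSiMe3, cat. Me3SiOTf, CH2Cl2, −40 °C, conditions that do not epoxidise alkenes) then gives 14.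

Second, the ozonolysis of step 7. Over-oxidation of the enoate and loss of the β-acyloxy aldehyde by elimination are the risks. The fallback sets out from 18 and comes back at 20. OsO4 (1 mol %)/NMO in acetone–water at 0 °C dihydroxylates only the electron-rich terminal alkene to the bench-stable diol (S)-6-[(2RS)-2,3-dihydroxypropyl]-5,6-dihydro-2H-pyran-2-one F4, which can be stored. NaIO4 on silica gel in CH2Cl2 cleaves it to 20 under neutral conditions immediately before the aldol.

Third, the aldol of step 8. The 1,3-anti preference of a β-acyloxy aldehyde may be only moderate (about 4:1 to 9:1). The fallback replaces substrate control by reagent control, sets out from 8 and comes back at 22. TBSCl/imidazole gives (S)-4-(tert-butyldimethylsilyloxy)tridecan-2-one F5. Enolisation with the Ipc2BCl antipode that attacks the si face of 20 ((+)-Ipc2BCl by Paterson's methyl ketone model) and Et3N, then addition of 20 at −78 °C (Paterson boron aldol, non-basic work-up), gives (S)-6-[(2R,6S)-6-(tert-butyldimethylsilyloxy)-2-hydroxy-4-oxopentadecyl]-5,6-dihydro-2H-pyran-2-one F6. HF·pyridine in THF removes the silyl group and gives 22.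

**Further compounds**
F1 | step 5 | (S)-N-cyclopentylidene-2-(methoxymethyl)pyrrolidin-1-amine | COC[C@@H]1CCCN1N=C1CCCC1
F2 | step 5 | (S)-N-[(S)-2-allylcyclopentylidene]-2-(methoxymethyl)pyrrolidin-1-amine | C=CC[C@@H]1CCCC1=NN1CCC[C@H]1COC
F3 | step 5 | (S)-2-allylcyclopentanone | C=CC[C@@H]1CCCC1=O
F4 | step 7 | (S)-6-[(2RS)-2,3-dihydroxypropyl]-5,6-dihydro-2H-pyran-2-one | OCC(O)C[C@@H]1CC=CC(=O)O1
F5 | step 8 | (S)-4-(tert-butyldimethylsilyloxy)tridecan-2-one | CCCCCCCCC[C@H](O[Si](C)(C)C(C)(C)C)CC(C)=O
F6 | step 8 | (S)-6-[(2R,6S)-6-(tert-butyldimethylsilyloxy)-2-hydroxy-4-oxopentadecyl]-5,6-dihydro-2H-pyran-2-one | CCCCCCCCC[C@H](O[Si](C)(C)C(C)(C)C)CC(=O)C[C@H](O)C[C@@H]1CC=CC(=O)O1
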